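**Plan**
1. Numbering as in germacranolides: C-1 furanone ketone, C-2=C-3, C-4 methine bearing C-15, C-5 CH2, C-6/C-7 lactone fusion, C-8 ester carbinol, C-9 CH2, C-10 quaternary bearing C-14, C-11/C-12/C-13 lactone α-carbon, carbonyl and methyl. Retrosynthetic cuts, in order: tiglate C–O; C-13 methyl back to a C-11=C-13 methylene; C-7–C-8 (nine-membered ring); lactone ester C–O and C-7=C-11 (butenolide); furanone O–C-3; C-1–C-2.
2. Enabling feature: C-8 (secondary oxygen) is bonded to C-7, the β-carbon of the lactone ring (C-6, O, C-12, C-11, C-7) whose α-carbon C-11 bears C-13. This β-(hydroxyalkyl)-α-methyl lactone is what an SE2′ allylation of a C-8 aldehyde by a 3-(bromomethyl)butenolide (Br–C-13–C-11=C-7) delivers, and the flat 2,5-disubstituted furanone ring (C-10, O, C-3, C-2, C-1) holds the two chain ends in reach.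
3. Forward: alkyne fragment (C-2 to C-7, C-15) from (S)-2-vinyloxirane; acyl fragment (C-1, C-8 to C-10, C-14) from (R)-citramalic acid; acetylide acylation; gold-catalysed furanone closure (first ring); acrylate ester and ring-closing metathesis to the bromobutenolide (second ring); chromium-mediated closure of the nine-membered ring (last ring); hydrogenation; tigloylation.
4. Stereochemistry: C-10 from citramalic acid; C-6 from the epoxide; C-4 by trans-selective lactone methylation (1,3-induction from C-6); C-7 and C-8 in the ring closure; C-11 by hydroxyl-directed hydrogenation; the (E)-ester from tigloyl chloride.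

Key step: step 17

Remark: in the given SMILES the two methyl groups of the ester side chain are cis, so the acyl group is the (E)-2-methylbut-2-enoyl (tigloyl) group, not the angeloyl group.

**Route**

Step 1
Reactants: 1 (S)-2-vinyloxirane; 2 dimethyl malonate
Product: 3 methyl (5R)-2-oxo-5-vinyltetrahydrofuran-3-carboxylate (both C-3 epimers)
Conditions: NaOMe (1.05 equiv), MeOH, 0 → 50 °C; then 1 M HCl
Reagents that add atoms: none
Why: Malonic ester alkylation by an epoxide followed by lactonisation: the uncatalysed soft sodium enolate should open the vinyl epoxide by SN2 attack at the unhindered terminal CH2 rather than at the allylic carbon, so the C–O stereocentre (future C-6) is retained, and the alkoxide closes onto one ester.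

Step 2
Reactants: 3 methyl (5R)-2-oxo-5-vinyltetrahydrofuran-3-carboxylate
Product: 5 (5R)-5-vinyldihydrofuran-2(3H)-one, via lactone acid 4 (not isolated)
Conditions: LiOH, THF/H2O, rt; 1 M HCl to pH 2, extraction; toluene, 110 °C
Reagents that add atoms: none
Why: Saponification, relactonisation on acidification and thermal decarboxylation of the β-carboxy lactone (malonic ester degradation) should leave the allylic stereocentre untouched.

Step 3
Reactants: 5 (5R)-5-vinyldihydrofuran-2(3H)-one
Product: 7 (3S,5R)-3-methyl-5-vinyldihydrofuran-2(3H)-one, via lithium enolate 6 (not isolated)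
Conditions: LiN(i-Pr)2, THF, −78 °C; MeI, −78 → −40 °C
Reagents that add atoms: iodomethane, CI
Why: Kinetic enolate alkylation of a γ-substituted butyrolactone: iodomethane should enter the face opposite the C-5 vinyl group (1,3-induction across the five-membered ring) to give the 3,5-trans lactone, which fixes the future C-4 (S) and its methyl C-15.

Step 4
Reactants: 7 (3S,5R)-3-methyl-5-vinyldihydrofuran-2(3H)-one
Product: 8 (3S,5R)-3-methyl-5-vinyltetrahydrofuran-2-ol (anomers)
Conditions: i-Bu2AlH (1.1 equiv), CH2Cl2, −78 °C; aq. potassium sodium tartrate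
Reagents that add atoms: none
Why: Low-temperature half-reduction of a γ-lactone with i-Bu2AlH stops at the aluminium hemiacetal and gives the lactol.

Step 5
Reactants: 8 (3S,5R)-3-methyl-5-vinyltetrahydrofuran-2-ol
Product: 9 (3R,5S)-5-methylhept-1-en-6-yn-3-ol
Conditions: Ohira–Bestmann reagent (1.5 equiv), K2CO3, MeOH, 0 °C → rt
Reagents that add atoms: dimethyl (1-diazo-2-oxopropyl)phosphonate, CC(=O)C(=[N+]=[N-])P(=O)(OC)OC
Why: Seyferth–Gilbert homologation on the open hydroxy-aldehyde tautomer of the lactol gives the terminal alkyne (future C-2≡C-3) and frees the C-6 hydroxyl, and the mild carbonate conditions should not epimerise the α-methyl centre.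

Step 6
Reactants: 9 (3R,5S)-5-methylhept-1-en-6-yn-3-ol
Product: 10 triethyl{[(3R,5S)-5-methylhept-1-en-6-yn-3-yl]oxy}silane
Conditions: Et3SiCl, imidazole, CH2Cl2, 0 °C
Reagents that add atoms: chlorotriethylsilane, CC[Si](Cl)(CC)CC
Why: Silylation of the secondary alcohol blocks the C-6 oxygen, which would otherwise compete by 5-exo attack on the ynone in step 11.

Step 7
Reactants: 11 (R)-citramalic acid
Product: 12 2-[(4R)-2,2,4-trimethyl-5-oxo-1,3-dioxolan-4-yl]acetic acid
Conditions: 2,2-dimethoxypropane, TsOH·H2O (cat.), rt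
Reagents that add atoms: 2,2-dimethoxypropane, COC(C)(C)OC
Why: Acetonide formation engages only the α-hydroxy acid as the five-membered dioxolanone, which tells the two carboxyl groups apart and activates C-1 as an acyl donor.

Step 8
Reactants: 12 2-[(4R)-2,2,4-trimethyl-5-oxo-1,3-dioxolan-4-yl]acetic acid
Product: 13 (5R)-5-(2-hydroxyethyl)-2,2,5-trimethyl-1,3-dioxolan-4-one
Conditions: BH3·SMe2, THF, 0 °C → rt; MeOH
Reagents that add atoms: none
Why: Borane reduces the free carboxylic acid (through its acyloxyborane) much faster than the dioxolanone ester, giving the C-8 primary alcohol.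

Step 9
Reactants: 13 (5R)-5-(2-hydroxyethyl)-2,2,5-trimethyl-1,3-dioxolan-4-one
Product: 14 (5R)-5-{2-[(tert-butyldimethylsilyl)oxy]ethyl}-2,2,5-trimethyl-1,3-dioxolan-4-one
Conditions: t-BuMe2SiCl, imidazole, DMF, 0 °C → rt
Reagents that add atoms: tert-butylchlorodimethylsilane, CC(C)(C)[Si](C)(C)Cl
Why: Prompt silylation of the primary alcohol prevents its translactonisation onto the dioxolanone carbonyl and protects C-8 until step 15.

Step 10
Reactants: 10 triethyl{[(3R,5S)-5-methylhept-1-en-6-yn-3-yl]oxy}silane; 14 (5R)-5-{2-[(tert-butyldimethylsilyl)oxy]ethyl}-2,2,5-trimethyl-1,3-dioxolan-4-one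
Product: 16 (3R,7S,9R)-1-[(tert-butyldimethylsilyl)oxy]-3-hydroxy-3,7-dimethyl-9-[(triethylsilyl)oxy]undec-10-en-5-yn-4-one, via lithium acetylide 15 (not isolated)
Conditions: n-BuLi (1.05 equiv), THF, −78 °C; then 14, −78 → −40 °C; AcOH at −78 °C, aq. NH4Cl
Reagents that add atoms: none
Why: Acylation of a lithium acetylide by a dioxolanone: the hemiketal alkoxide should persist at low temperature, which prevents a second addition, and collapse on work-up with loss of acetone to the α′-hydroxy ynone, the quaternary carbinol C-10 (R) coming unchanged from citramalic acid.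

Step 11
Reactants: 16 (3R,7S,9R)-1-[(tert-butyldimethylsilyl)oxy]-3-hydroxy-3,7-dimethyl-9-[(triethylsilyl)oxy]undec-10-en-5-yn-4-one
Product: 17 (2R)-2-{2-[(tert-butyldimethylsilyl)oxy]ethyl}-2-methyl-5-{(2S,4R)-4-[(triethylsilyl)oxy]hex-5-en-2-yl}furan-3(2H)-one
Conditions: (Ph3P)AuCl (5 mol %), AgOTf (5 mol %), toluene, rt
Reagents that add atoms: none
Why: Gold-catalysed 5-endo-dig hydroalkoxylation of the ynone by the tertiary hydroxyl, then protodeauration, closes the furanone ring (C-10, O, C-3, C-2, C-1) under neutral conditions that should not epimerise the propargylic C-4.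

Step 12
Reactants: 17 (2R)-2-{2-[(tert-butyldimethylsilyl)oxy]ethyl}-2-methyl-5-{(2S,4R)-4-[(triethylsilyl)oxy]hex-5-en-2-yl}furan-3(2H)-one
Product: 18 (2R)-2-{2-[(tert-butyldimethylsilyl)oxy]ethyl}-5-[(2S,4R)-4-hydroxyhex-5-en-2-yl]-2-methylfuran-3(2H)-one
Conditions: PPTS (0.2 equiv), MeOH/CH2Cl2, 0 °C
Reagents that add atoms: none
Why: Acid-catalysed methanolysis cleaves the secondary triethylsilyl ether much faster than the primary tert-butyldimethylsilyl ether.

Step 13
Reactants: 18 (2R)-2-{2-[(tert-butyldimethylsilyl)oxy]ethyl}-5-[(2S,4R)-4-hydroxyhex-5-en-2-yl]-2-methylfuran-3(2H)-one; 19 2-(bromomethyl)acrylic acid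
Product: 20 (3R,5S)-5-[(5R)-5-{2-[(tert-butyldimethylsilyl)oxy]ethyl}-5-methyl-4-oxo-4,5-dihydrofuran-2-yl]hex-1-en-3-yl 2-(bromomethyl)prop-2-enoate
Conditions: DCC, DMAP (5 mol %), CH2Cl2, −10 → 0 °C
Reagents that add atoms: none
Why: Steglich esterification of the allylic alcohol with retention at C-6; low temperature and only catalytic DMAP limit attack of the amine on the allylic bromide.

Step 14
Reactants: 20 (3R,5S)-5-[(5R)-5-{2-[(tert-butyldimethylsilyl)oxy]ethyl}-5-methyl-4-oxo-4,5-dihydrofuran-2-yl]hex-1-en-3-yl 2-(bromomethyl)prop-2-enoate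
Product: 21 (5R)-3-(bromomethyl)-5-{(2S)-2-[(5R)-5-{2-[(tert-butyldimethylsilyl)oxy]ethyl}-5-methyl-4-oxo-4,5-dihydrofuran-2-yl]propyl}furan-2(5H)-one
Conditions: second-generation Hoveyda–Grubbs catalyst (10 mol %), toluene (0.005 M), 80 °C
Reagents that add atoms: none
Why: Ring-closing metathesis of an allylic acrylate to a butenolide closes the lactone ring (C-6, O, C-12, C-11, C-7): the phosphine-free ruthenium carbene should tolerate the allylic bromide, load on the vinyl group and close onto the 1,1-disubstituted acrylate with loss of ethylene, while the trisubstituted furanone alkene is inert.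

Step 15
Reactants: 21 (5R)-3-(bromomethyl)-5-{(2S)-2-[(5R)-5-{2-[(tert-butyldimethylsilyl)oxy]ethyl}-5-methyl-4-oxo-4,5-dihydrofuran-2-yl]propyl}furan-2(5H)-one
Product: 22 (5R)-3-(bromomethyl)-5-{(2S)-2-[(5R)-5-(2-hydroxyethyl)-5-methyl-4-oxo-4,5-dihydrofuran-2-yl]propyl}furan-2(5H)-one
Conditions: 48% aq. HF, MeCN, 0 °C
Reagents that add atoms: none
Why: Aqueous HF in acetonitrile cleaves the primary silyl ether without an amine or fluoride salt that could displace the allylic bromide.

Step 16
Reactants: 22 (5R)-3-(bromomethyl)-5-{(2S)-2-[(5R)-5-(2-hydroxyethyl)-5-methyl-4-oxo-4,5-dihydrofuran-2-yl]propyl}furan-2(5H)-one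
Product: 23 2-[(2R)-5-{(2S)-1-[(2R)-4-(bromomethyl)-5-oxo-2,5-dihydrofuran-2-yl]propan-2-yl}-2-methyl-3-oxo-2,3-dihydrofuran-2-yl]acetaldehyde
Conditions: Dess–Martin periodinane, CH2Cl2, 0 °C → rt; filtration through silica, used at once
Reagents that add atoms: none
Why: Dess–Martin oxidation under non-basic conditions should give the β-alkoxy aldehyde without retro-oxa-Michael opening of the furanone.

Step 17
Reactants: 23 2-[(2R)-5-{(2S)-1-[(2R)-4-(bromomethyl)-5-oxo-2,5-dihydrofuran-2-yl]propan-2-yl}-2-methyl-3-oxo-2,3-dihydrofuran-2-yl]acetaldehyde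
Product: 25 (4S,6R,7R,8S,10R)-8-hydroxy-1-oxo-3,10-epoxygermacra-2,11(13)-dien-12,6-olide, via allylchromium species 24 (not isolated)
Conditions: CrCl2 (8 equiv), degassed THF, rt, slow addition of 23 over 10 h (final 0.002 M); aq. NH4Cl
Reagents that add atoms: none
Why: Two equivalents of divalent chromium reduce the allylic C–Br bond to the allylchromium species 24 (trivalent chromium on C-13), which adds to the aldehyde carbon C-8 through its γ-carbon C-7 (SE2′) in a closed six-membered Zimmerman–Traxler transition state and moves the double bond to C-11=C-13; the closest known reactions are intramolecular Nozaki–Hiyama–Kishi allylations that close medium rings, including nine-membered rings bridging a furan, and the intermolecular Barbier allylation of aldehydes by 3-(bromomethyl)butenolides. The nine-membered oxa-bridged ring (C-8, C-9, C-10, O, C-3, C-4, C-5, C-6, C-7) is closed in the 9-exo-trig mode at the aldehyde, with the furanone and the butenolide already in place. C-7 is controlled by the C-6 stereocentre: the aldehyde should be taken up on the butenolide face opposite the C-5 substituent, which the six-atom tether can reach and which gives the less strained 6,7-trans fusion. C-8 is controlled by the locked allyl geometry: C-6 is trans to the CH2Cr group across C-7=C-11, an (E)-crotyl-type reagent, and the chair transition state with the ring chain equatorial gives 8-OH anti to C-6 (8S). The step needs chemoselectivity for the aldehyde over the furanone ketone and the lactone, and ring closure over oligomerisation; allylchromium reagents add to aldehydes far faster than to ketones or esters, the planar furanone holds the chain ends close, and slow addition at high dilution suppresses intermolecular reaction.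

Step 18
Reactants: 25 (4S,6R,7R,8S,10R)-8-hydroxy-1-oxo-3,10-epoxygermacra-2,11(13)-dien-12,6-olide
Product: 26 (4S,6R,7R,8S,10R,11S)-8-hydroxy-1-oxo-3,10-epoxygermacr-2-en-12,6-olide
Conditions: H2 (40 bar), [Rh(nbd)(dppb)]BF4 (10 mol %), CH2Cl2, rt
Reagents that add atoms: none
Why: Hydroxyl-directed homogeneous hydrogenation: the homoallylic 8-OH should bind the cationic monovalent rhodium and deliver H2 to the face of the 1,1-disubstituted C-11=C-13 alkene that is cis to C-8, so that H-11 ends cis and the new methyl trans to C-8 (11S), while the trisubstituted furanone alkene is not reduced.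

Step 19
Reactants: 26 (4S,6R,7R,8S,10R,11S)-8-hydroxy-1-oxo-3,10-epoxygermacr-2-en-12,6-olide; 27 tigloyl chloride
Product: 28 (4S,6R,7S,8S,10R,11S)-1-oxo-8-tigloyloxy-3,10-epoxygermacr-2-en-12,6-olide (CNP0235937.1)
Conditions: DMAP (0.2 equiv), pyridine, CH2Cl2, 0 °C → rt
Reagents that add atoms: none
Why: DMAP-catalysed acylation of the secondary alcohol with retention at C-8; the (E) acyl chloride is the stable isomer and the weakly basic medium should avoid translactonisation and epimerisation.

**Compound list**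
1 | (S)-2-vinyloxirane | C=C[C@H]1CO1 | starting material
2 | dimethyl malonate | COC(=O)CC(=O)OC | starting material
3 | methyl (5R)-2-oxo-5-vinyltetrahydrofuran-3-carboxylate (C-3 epimers) | COC(=O)C1C[C@H](C=C)OC1=O | intermediate
4 | (5R)-2-oxo-5-vinyltetrahydrofuran-3-carboxylic acid (lactone acid, C-3 epimers) | OC(=O)C1C[C@H](C=C)OC1=O | intermediate
5 | (5R)-5-vinyldihydrofuran-2(3H)-one | O=C1CC[C@H](C=C)O1 | intermediate
6 | lithium (5R)-5-vinyl-4,5-dihydrofuran-2-olate (lithium enolate of 5) | [Li]OC1=CC[C@H](C=C)O1 | intermediate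
7 | (3S,5R)-3-methyl-5-vinyldihydrofuran-2(3H)-one (3,5-trans) | O=C1[C@@H](C)C[C@H](C=C)O1 | intermediate
8 | (3S,5R)-3-methyl-5-vinyltetrahydrofuran-2-ol (anomers) | OC1[C@@H](C)C[C@H](C=C)O1 | intermediate
9 | (3R,5S)-5-methylhept-1-en-6-yn-3-ol | C#C[C@@H](C)C[C@H](C=C)O | intermediate
10 | triethyl{[(3R,5S)-5-methylhept-1-en-6-yn-3-yl]oxy}silane | C#C[C@@H](C)C[C@H](C=C)O[Si](CC)(CC)CC | intermediate
11 | (R)-citramalic acid, (2R)-2-hydroxy-2-methylbutanedioic acid | OC(=O)C[C@@](C(=O)O)(C)O | starting material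
12 | 2-[(4R)-2,2,4-trimethyl-5-oxo-1,3-dioxolan-4-yl]acetic acid | OC(=O)C[C@@]1(C)OC(C)(C)OC1=O | intermediate
13 | (5R)-5-(2-hydroxyethyl)-2,2,5-trimethyl-1,3-dioxolan-4-one | OCC[C@@]1(C)OC(C)(C)OC1=O | intermediate
14 | (5R)-5-{2-[(tert-butyldimethylsilyl)oxy]ethyl}-2,2,5-trimethyl-1,3-dioxolan-4-one | CC(C)(C)[Si](C)(C)OCC[C@@]1(C)OC(C)(C)OC1=O | intermediate
15 | {(3S,5R)-3-methyl-5-[(triethylsilyl)oxy]hept-6-en-1-yn-1-yl}lithium (lithium acetylide of 10) | [Li]C#C[C@@H](C)C[C@H](C=C)O[Si](CC)(CC)CC | intermediate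
16 | (3R,7S,9R)-1-[(tert-butyldimethylsilyl)oxy]-3-hydroxy-3,7-dimethyl-9-[(triethylsilyl)oxy]undec-10-en-5-yn-4-one | CC(C)(C)[Si](C)(C)OCC[C@@](C(=O)C#C[C@@H](C)C[C@H](C=C)O[Si](CC)(CC)CC)(C)O | intermediate
17 | (2R)-2-{2-[(tert-butyldimethylsilyl)oxy]ethyl}-2-methyl-5-{(2S,4R)-4-[(triethylsilyl)oxy]hex-5-en-2-yl}furan-3(2H)-one | CC(C)(C)[Si](C)(C)OCC[C@@]1(C)OC(=CC1=O)[C@@H](C)C[C@H](C=C)O[Si](CC)(CC)CC | intermediate
18 | (2R)-2-{2-[(tert-butyldimethylsilyl)oxy]ethyl}-5-[(2S,4R)-4-hydroxyhex-5-en-2-yl]-2-methylfuran-3(2H)-one | CC(C)(C)[Si](C)(C)OCC[C@@]1(C)OC(=CC1=O)[C@@H](C)C[C@H](C=C)O | intermediate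
19 | 2-(bromomethyl)acrylic acid | OC(=O)C(=C)CBr | starting material
20 | (3R,5S)-5-[(5R)-5-{2-[(tert-butyldimethylsilyl)oxy]ethyl}-5-methyl-4-oxo-4,5-dihydrofuran-2-yl]hex-1-en-3-yl 2-(bromomethyl)prop-2-enoate | CC(C)(C)[Si](C)(C)OCC[C@@]1(C)OC(=CC1=O)[C@@H](C)C[C@H](C=C)OC(=O)C(=C)CBr | intermediate
21 | (5R)-3-(bromomethyl)-5-{(2S)-2-[(5R)-5-{2-[(tert-butyldimethylsilyl)oxy]ethyl}-5-methyl-4-oxo-4,5-dihydrofuran-2-yl]propyl}furan-2(5H)-one | CC(C)(C)[Si](C)(C)OCC[C@@]1(C)OC(=CC1=O)[C@@H](C)C[C@H]1OC(=O)C(CBr)=C1 | intermediate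
22 | (5R)-3-(bromomethyl)-5-{(2S)-2-[(5R)-5-(2-hydroxyethyl)-5-methyl-4-oxo-4,5-dihydrofuran-2-yl]propyl}furan-2(5H)-one | OCC[C@@]1(C)OC(=CC1=O)[C@@H](C)C[C@H]1OC(=O)C(CBr)=C1 | intermediate
23 | 2-[(2R)-5-{(2S)-1-[(2R)-4-(bromomethyl)-5-oxo-2,5-dihydrofuran-2-yl]propan-2-yl}-2-methyl-3-oxo-2,3-dihydrofuran-2-yl]acetaldehyde | O=CC[C@@]1(C)OC(=CC1=O)[C@@H](C)C[C@H]1OC(=O)C(CBr)=C1 | intermediate
24 | allylchromium species: 23 with CrCl2 in place of Br on C-13 | O=CC[C@@]1(C)OC(=CC1=O)[C@@H](C)C[C@H]1OC(=O)C(C[Cr](Cl)Cl)=C1 | intermediate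
25 | (4S,6R,7R,8S,10R)-8-hydroxy-1-oxo-3,10-epoxygermacra-2,11(13)-dien-12,6-olide | O[C@H]1C[C@@]2(C)OC(=CC2=O)[C@@H](C)C[C@H]2OC(=O)C(=C)[C@H]12 | intermediate
26 | (4S,6R,7R,8S,10R,11S)-8-hydroxy-1-oxo-3,10-epoxygermacr-2-en-12,6-olide | O[C@H]1C[C@@]2(C)OC(=CC2=O)[C@@H](C)C[C@H]2OC(=O)[C@@H](C)[C@H]12 | intermediate
27 | tigloyl chloride, (2E)-2-methylbut-2-enoyl chloride | C/C=C(\C)C(Cl)=O | starting material
28 | (4S,6R,7S,8S,10R,11S)-1-oxo-8-tigloyloxy-3,10-epoxygermacr-2-en-12,6-olide (CNP0235937.1) | C/C=C(\C)C(=O)O[C@H]1C[C@@]2(C)OC(=CC2=O)[C@@H](C)C[C@H]2OC(=O)[C@@H](C)[C@H]12 | target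

**Totals and risks**
Total steps: 19. Longest linear sequence: 16 steps (steps 1–6 and 10–19).

Step 17 (ring closure). Intermolecular allylation could outrun closure of the strained nine-membered ring, or the allylchromium could be protonated before it reaches the aldehyde. The fallback replaces the metal generated in situ by a stable allylstannane and closes the ring by Lewis-acid-promoted SE2′ addition through an open transition state. Bromo alcohol 22 would be treated with (Bu3Sn)2 and catalytic Pd(PPh3)4 in THF to give the allylstannane alcohol F1. Dess–Martin oxidation would give the stannyl aldehyde F2. BF3·OEt2 in CH2Cl2 at −78 °C under high dilution would then close the ring to 25, where the route is rejoined.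

Step 14 (butenolide metathesis). The allylic bromide could be lost to the catalyst (or already to DMAP in step 13), and ring closure onto the 1,1-disubstituted, electron-poor acrylate could be slow. The fallback installs the bromine after the ring is made. Alcohol 18 would be acylated with methacryloyl chloride (Et3N, DMAP) to the methacrylate F3. Ring-closing metathesis with second-generation Grubbs catalyst would give the α-methylbutenolide F4. Wohl–Ziegler bromination of the allylic methyl (NBS, catalytic AIBN, PhCF3, 80 °C) would give 21.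

Step 18 (C-11). Hydrogen could be delivered to the wrong face if the hydroxyl does not direct, or the exocyclic double bond could migrate into the lactone ring. The fallback sets C-11 by conjugate hydride addition and thermodynamic control instead. Alcohol 25 would first be acylated with 27 (DMAP, pyridine) to the 8-O-tigloyl methylene lactone F5. Chemoselective 1,4-reduction of the unhindered methylene lactone with [(Ph3P)CuH]6 in wet toluene would give 28 together with its 11-epimer F6. Brief treatment of the mixture with catalytic DBU in CH2Cl2 would epimerise F6 at C-11 to the more stable isomer with the methyl trans to C-8, converging on 28.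

**Further compounds**
F1 | step 17 | (5R)-5-{(2S)-2-[(5R)-5-(2-hydroxyethyl)-5-methyl-4-oxo-4,5-dihydrofuran-2-yl]propyl}-3-[(tributylstannyl)methyl]furan-2(5H)-one | OCC[C@@]1(C)OC(=CC1=O)[C@@H](C)C[C@H]1OC(=O)C(C[Sn](CCCC)(CCCC)CCCC)=C1
F2 | step 17 | 2-[(2R)-2-methyl-3-oxo-5-{(2S)-1-[(2R)-5-oxo-4-[(tributylstannyl)methyl]-2,5-dihydrofuran-2-yl]propan-2-yl}-2,3-dihydrofuran-2-yl]acetaldehyde | O=CC[C@@]1(C)OC(=CC1=O)[C@@H](C)C[C@H]1OC(=O)C(C[Sn](CCCC)(CCCC)CCCC)=C1
F3 | step 14 | (3R,5S)-5-[(5R)-5-{2-[(tert-butyldimethylsilyl)oxy]ethyl}-5-methyl-4-oxo-4,5-dihydrofuran-2-yl]hex-1-en-3-yl 2-methylprop-2-enoate | CC(C)(C)[Si](C)(C)OCC[C@@]1(C)OC(=CC1=O)[C@@H](C)C[C@H](C=C)OC(=O)C(C)=C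
F4 | step 14 | (5R)-5-{(2S)-2-[(5R)-5-{2-[(tert-butyldimethylsilyl)oxy]ethyl}-5-methyl-4-oxo-4,5-dihydrofuran-2-yl]propyl}-3-methylfuran-2(5H)-one | CC(C)(C)[Si](C)(C)OCC[C@@]1(C)OC(=CC1=O)[C@@H](C)C[C@H]1OC(=O)C(C)=C1
F5 | step 18 | (4S,6R,7S,8S,10R)-1-oxo-8-tigloyloxy-3,10-epoxygermacra-2,11(13)-dien-12,6-olide | C/C=C(\C)C(=O)O[C@H]1C[C@@]2(C)OC(=CC2=O)[C@@H](C)C[C@H]2OC(=O)C(=C)[C@H]12
F6 | step 18 | (4S,6R,7S,8S,10R,11R)-1-oxo-8-tigloyloxy-3,10-epoxygermacr-2-en-12,6-olide (11-epimer of 28) | C/C=C(\C)C(=O)O[C@H]1C[C@@]2(C)OC(=CC2=O)[C@@H](C)C[C@H]2OC(=O)[C@H](C)[C@H]12
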